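**Retrosynthetic overview**
1. Target 20 ⇐ diol 17 + 4-acetoxybenzoyl chloride 18 (acylation of the secondary C4 hydroxyl, then release of the phenol).
2. 17 ⇐ β-hydroxy ketone 16 (hydroxyl-directed reduction sets C4) ⇐ dienone 14 by a proposed new copper-catalysed conjugate borylation/oxidation that sets C3 and the trans ring fusion at C3a.
3. 14 ⇐ ring-closing metathesis (C6=C7) of monocyclic diene 12: the seven-membered ring B is closed second, onto a preformed cyclopentene ring A.
4. 12 ⇐ enal 11 ⇐ alkenyl triflate 10 ⇐ (R)-2-allyl-2-methylcyclopentanone 4 (acetone aldol/dehydration, reductive triflation, formylation, methallyl addition).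
5. 4 ⇐ racemic allyl β-ketoester 3 by palladium-catalysed decarboxylative asymmetric allylic alkylation (sets the quaternary C8a) ⇐ diallyl adipate 1 (Dieckmann closure of ring A first).

Assumption: the target is taken exactly as its SMILES specifies, (3S,3aS,4R,8aR) in azulene numbering (C3 = carbinol carbon with isopropyl, C3a/C8a = ring fusion H/CH3, C4 = ester carbon, C6=C7 = ring alkene); 8a-CH3, the C3 isopropyl and the C4 aroyloxy group lie on one face, the C3 hydroxyl and H-3a on the other.
Note: the enantiomeric excess from step 2 (about 90% expected) is raised to a single enantiomer by recrystallising diol 17.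

**Route**

Step 1
Reactants: 1 diallyl adipate
Product: 3 rac-allyl 1-methyl-2-oxocyclopentane-1-carboxylate, via sodium enolate 2 (not isolated)
Conditions: NaH (1.1 equiv), allyl alcohol (cat.), THF, 40 °C; then MeI, rt
Reagents that add atoms: iodomethane, CI
Why: Dieckmann condensation of the symmetric diester gives the sodium β-ketoester enolate, which is C-methylated in the same flask (enolate alkylation); the quaternary carbon is formed racemic and is made stereoconvergent in step 2.

Step 2
Reactants: 3 rac-allyl 1-methyl-2-oxocyclopentane-1-carboxylate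
Product: 4 (R)-2-allyl-2-methylcyclopentan-1-one
Conditions: Pd2(dba)3 (2.5 mol%), (R)-(CF3)3-t-BuPHOX [(R)-4-tert-butyl-2-{2-[bis(4-trifluoromethylphenyl)phosphino]-5-(trifluoromethyl)phenyl}-4,5-dihydrooxazole] (6 mol%), toluene, 25 °C
Reagents that add atoms: none
Why: Palladium-catalysed decarboxylative asymmetric allylic alkylation (Tsuji-type): ionisation by zerovalent palladium and loss of CO2 give a prochiral enolate/π-allyl pair whose recombination is controlled by the PHOX ligand, so both enantiomers of 3 converge on the (R) quaternary centre (the (S) ligand is the one that gives the (S) ketone).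

Step 3
Reactants: 4 (R)-2-allyl-2-methylcyclopentan-1-one
Product: 6 (2R)-2-allyl-5-(2-hydroxypropan-2-yl)-2-methylcyclopentan-1-one (C5 epimer mixture), via lithium enolate 5 (not isolated)
Conditions: LiN(i-Pr)2 (1.05 equiv), THF, −78 °C; then acetone, −78 °C; AcOH quench at −78 °C
Reagents that add atoms: acetone, CC(C)=O
Why: Crossed aldol addition: the ketone can enolise only at C5, and its lithium enolate adds to acetone with a cold quench to avoid retro-aldol; the C5 configuration is irrelevant because it is erased in steps 4 and 5.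

Step 4
Reactants: 6 (2R)-2-allyl-5-(2-hydroxypropan-2-yl)-2-methylcyclopentan-1-one
Product: 8 (R)-2-allyl-2-methyl-5-(propan-2-ylidene)cyclopentan-1-one, via tertiary mesylate 7 (not isolated)
Conditions: MsCl, Et3N, DMAP (cat.), CH2Cl2, 0 °C to rt; then DBU, rt
Reagents that add atoms: methanesulfonyl chloride, CS(=O)(=O)Cl (mesyl group of 7 only)
Why: Aldol dehydration by mesylation of the tertiary alcohol and E1cB elimination through the ketone enolate, with DBU equilibrating any isopropenyl isomer into conjugation; the quaternary centre is not touched.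

Step 5
Reactants: 8 (R)-2-allyl-2-methyl-5-(propan-2-ylidene)cyclopentan-1-one
Product: 10 (R)-5-allyl-2-isopropyl-5-methylcyclopent-1-en-1-yl trifluoromethanesulfonate, via lithium enolate 9 (not isolated)
Conditions: LiBH(s-Bu)3, THF, −78 °C; then PhNTf2, −78 to 0 °C
Reagents that add atoms: N-phenylbis(trifluoromethanesulfonimide), O=S(=O)(N(c1ccccc1)S(=O)(=O)C(F)(F)F)C(F)(F)F
Why: Conjugate (1,4) hydride reduction of the s-cis enone generates a single fully substituted enolate that is trapped on oxygen by PhNTf2 (reductive enol triflation), fixing the alkene next to the quaternary carbon.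

Step 6
Reactants: 10 (R)-5-allyl-2-isopropyl-5-methylcyclopent-1-en-1-yl trifluoromethanesulfonate
Product: 11 (R)-5-allyl-2-isopropyl-5-methylcyclopent-1-ene-1-carbaldehyde
Conditions: Pd(PPh3)4 (5 mol%), CO (3 atm), Bu3SnH (slow addition), THF, 50 °C
Reagents that add atoms: carbon monoxide, [C-]#[O+]
Why: Palladium-catalysed reductive carbonylation (formylation) of an alkenyl triflate: oxidative addition of zerovalent palladium, CO insertion and hydride transfer from tin give the enal; no stereocentre is involved.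

Step 7
Reactants: 11 (R)-5-allyl-2-isopropyl-5-methylcyclopent-1-ene-1-carbaldehyde
Product: 12 1-[(5R)-5-allyl-2-isopropyl-5-methylcyclopent-1-en-1-yl]-3-methylbut-3-en-1-ol (carbinol epimer mixture)
Conditions: CH2=C(CH3)CH2MgCl, THF, −78 °C; aq. NH4Cl
Reagents that add atoms: 2-methylallylmagnesium chloride, CC(=C)C[Mg]Cl
Why: Grignard 1,2-addition of an allylic organomagnesium to the hindered enal; the new carbinol configuration is left uncontrolled because it is oxidised away in step 9.

Step 8
Reactants: 12 1-[(5R)-5-allyl-2-isopropyl-5-methylcyclopent-1-en-1-yl]-3-methylbut-3-en-1-ol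
Product: 13 (8aR)-3-isopropyl-6,8a-dimethyl-1,2,4,5,8,8a-hexahydroazulen-4-ol (C4 epimer mixture)
Conditions: second-generation Grubbs catalyst, RuCl2(=CHPh)(PCy3)(H2IMes) (5 mol%), CH2Cl2 (0.005 M), 40 °C
Reagents that add atoms: none
Why: Ring-closing olefin metathesis joins the allyl group and the 1,1-disubstituted methallyl alkene with loss of ethylene, closing ring B as a trisubstituted cycloheptene while the tetrasubstituted ring A alkene stays inert; no stereocentre is formed.

Step 9
Reactants: 13 (8aR)-3-isopropyl-6,8a-dimethyl-1,2,4,5,8,8a-hexahydroazulen-4-ol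
Product: 14 (8aR)-3-isopropyl-6,8a-dimethyl-1,2,8,8a-tetrahydroazulen-4(5H)-one
Conditions: Dess–Martin periodinane, NaHCO3, CH2Cl2, 0 °C
Reagents that add atoms: none
Why: Dess–Martin oxidation under buffered, non-enolising conditions merges both carbinol epimers into one dienone without moving the β,γ-alkene into conjugation.

Step 10
Reactants: 14 (8aR)-3-isopropyl-6,8a-dimethyl-1,2,8,8a-tetrahydroazulen-4(5H)-one
Product: 16 (3S,3aR,8aR)-3-hydroxy-3-isopropyl-6,8a-dimethyl-1,2,3,3a,8,8a-hexahydroazulen-4(5H)-one, via β-boryl ketone 15 (not isolated)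
Conditions: CuCl (10 mol%), 1,3-dicyclohexylimidazolium chloride (10 mol%), NaOt-Bu (25 mol%), bis(pinacolato)diboron (1.5 equiv), MeOH (2 equiv), THF, 0 °C to rt; then NaBO3·4H2O, THF/H2O, 0 °C to rt
Reagents that add atoms: bis(pinacolato)diboron, CC1(C)OB(OC1(C)C)B1OC(C)(C)C(C)(C)O1 (boryl group of 15); sodium perborate, [Na+].[Na+].O[B-]1(O)OO[B-](O)(O)OO1 (hydroxyl oxygen of 16)
Why: Proposed new method: copper-catalysed conjugate borylation of a fully substituted (tetrasubstituted) ring-fusion enone followed by stereoretentive C–B oxidation, in effect a trans-selective conjugate hydration; a small, strongly donating 1,3-dicyclohexylimidazol-2-ylidene ligand on monovalent copper gives a compact LCu–B(pin) that can transfer boron to the congested C3 from the face opposite the 8a-methyl group, MeOH then protonates the copper enolate at C3a from the same open face (the other face is flanked by the 8a-methyl and the C3 isopropyl groups), which sets the trans ring fusion, and perborate replaces boron by hydroxyl with retention to give the (3S) carbinol; the closest known reaction type is the copper–boryl β-borylation of β,β-disubstituted enones and enoates to tertiary boronates, which has not been shown on tetrasubstituted enones or used to set a ring fusion.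

Step 11
Reactants: 16 (3S,3aR,8aR)-3-hydroxy-3-isopropyl-6,8a-dimethyl-1,2,3,3a,8,8a-hexahydroazulen-4(5H)-one
Product: 17 (3S,3aS,4R,8aR)-3-isopropyl-6,8a-dimethyl-1,2,3,3a,4,5,8,8a-octahydroazulene-3,4-diol
Conditions: Me4NBH(OAc)3 (5 equiv), MeCN/AcOH (1:1), −30 °C
Reagents that add atoms: none
Why: Evans–Saksena hydroxyl-directed reduction: the C3 alkoxide exchanges onto boron and delivers hydride intramolecularly to the ketone face on its own side, which is also the face away from the 8a-methyl group, giving the (4R) alcohol.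

Step 12
Reactants: 17 (3S,3aS,4R,8aR)-3-isopropyl-6,8a-dimethyl-1,2,3,3a,4,5,8,8a-octahydroazulene-3,4-diol; 18 4-acetoxybenzoyl chloride
Product: 19 (3S,3aS,4R,8aR)-3-hydroxy-3-isopropyl-6,8a-dimethyl-1,2,3,3a,4,5,8,8a-octahydroazulen-4-yl 4-acetoxybenzoate
Conditions: Et3N, DMAP (0.2 equiv), CH2Cl2, 0 °C to rt
Reagents that add atoms: none
Why: DMAP-catalysed acylation (nucleophilic catalysis) occurs only at the secondary C4 hydroxyl because the tertiary C3 hydroxyl is too hindered, with retention at C4.

Step 13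
Reactants: 19 (3S,3aS,4R,8aR)-3-hydroxy-3-isopropyl-6,8a-dimethyl-1,2,3,3a,4,5,8,8a-octahydroazulen-4-yl 4-acetoxybenzoate
Product: 20 (3S,3aS,4R,8aR)-3-hydroxy-3-isopropyl-6,8a-dimethyl-1,2,3,3a,4,5,8,8a-octahydroazulen-4-yl 4-hydroxybenzoate
Conditions: pyrrolidine (2 equiv), CH2Cl2, 0 °C to rt
Reagents that add atoms: none
Why: Chemoselective aminolysis of the activated aryl acetate by pyrrolidine frees the phenol while the hindered secondary benzoate stays intact; no stereocentre is affected.

**Compound list**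
1 | diallyl adipate (diprop-2-en-1-yl hexanedioate) | C=CCOC(=O)CCCCC(=O)OCC=C | starting material
2 | sodium 2-[(prop-2-en-1-yloxy)carbonyl]cyclopent-1-en-1-olate | C=CCOC(=O)C1=C([O-])CCC1.[Na+] | intermediate
3 | rac-allyl 1-methyl-2-oxocyclopentane-1-carboxylate | C=CCOC(=O)C1(C)CCCC1=O | intermediate
4 | (R)-2-allyl-2-methylcyclopentan-1-one | C=CC[C@@]1(C)CCCC1=O | intermediate
5 | lithium (R)-5-allyl-5-methylcyclopent-1-en-1-olate | C=CC[C@@]1(C)CCC=C1[O-].[Li+] | intermediate
6 | (2R)-2-allyl-5-(2-hydroxypropan-2-yl)-2-methylcyclopentan-1-one (C5 epimer mixture) | C=CC[C@@]1(C)CCC(C(C)(C)O)C1=O | intermediate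
7 | 2-[(3R)-3-allyl-3-methyl-2-oxocyclopentyl]propan-2-yl methanesulfonate | C=CC[C@@]1(C)CCC(C(C)(C)OS(C)(=O)=O)C1=O | intermediate
8 | (R)-2-allyl-2-methyl-5-(propan-2-ylidene)cyclopentan-1-one | C=CC[C@@]1(C)CCC(=C(C)C)C1=O | intermediate
9 | lithium (R)-5-allyl-2-isopropyl-5-methylcyclopent-1-en-1-olate | C=CC[C@@]1(C)CCC(C(C)C)=C1[O-].[Li+] | intermediate
10 | (R)-5-allyl-2-isopropyl-5-methylcyclopent-1-en-1-yl trifluoromethanesulfonate | C=CC[C@@]1(C)CCC(C(C)C)=C1OS(=O)(=O)C(F)(F)F | intermediate
11 | (R)-5-allyl-2-isopropyl-5-methylcyclopent-1-ene-1-carbaldehyde | C=CC[C@@]1(C)CCC(C(C)C)=C1C=O | intermediate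
12 | 1-[(5R)-5-allyl-2-isopropyl-5-methylcyclopent-1-en-1-yl]-3-methylbut-3-en-1-ol (carbinol epimer mixture) | C=CC[C@@]1(C)CCC(C(C)C)=C1C(O)CC(C)=C | intermediate
13 | (8aR)-3-isopropyl-6,8a-dimethyl-1,2,4,5,8,8a-hexahydroazulen-4-ol (C4 epimer mixture) | CC1=CC[C@@]2(C)CCC(C(C)C)=C2C(O)C1 | intermediate
14 | (8aR)-3-isopropyl-6,8a-dimethyl-1,2,8,8a-tetrahydroazulen-4(5H)-one | CC1=CC[C@@]2(C)CCC(C(C)C)=C2C(=O)C1 | intermediate
15 | (3R,3aS,8aR)-3-isopropyl-6,8a-dimethyl-3-(4,4,5,5-tetramethyl-1,3,2-dioxaborolan-2-yl)-1,2,3,3a,8,8a-hexahydroazulen-4(5H)-one | CC1=CC[C@@]2(C)CC[C@](B3OC(C)(C)C(C)(C)O3)(C(C)C)[C@@H]2C(=O)C1 | intermediate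
16 | (3S,3aR,8aR)-3-hydroxy-3-isopropyl-6,8a-dimethyl-1,2,3,3a,8,8a-hexahydroazulen-4(5H)-one | CC1=CC[C@@]2(C)CC[C@](O)(C(C)C)[C@@H]2C(=O)C1 | intermediate
17 | (3S,3aS,4R,8aR)-3-isopropyl-6,8a-dimethyl-1,2,3,3a,4,5,8,8a-octahydroazulene-3,4-diol | CC1=CC[C@@]2(C)CC[C@](O)(C(C)C)[C@@H]2[C@H](O)C1 | intermediate
18 | 4-acetoxybenzoyl chloride | CC(=O)Oc1ccc(cc1)C(Cl)=O | starting material
19 | (3S,3aS,4R,8aR)-3-hydroxy-3-isopropyl-6,8a-dimethyl-1,2,3,3a,4,5,8,8a-octahydroazulen-4-yl 4-acetoxybenzoate | CC1=CC[C@@]2(C)CC[C@](O)(C(C)C)[C@@H]2[C@H](OC(=O)c2ccc(OC(C)=O)cc2)C1 | intermediate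
20 | (3S,3aS,4R,8aR)-3-hydroxy-3-isopropyl-6,8a-dimethyl-1,2,3,3a,4,5,8,8a-octahydroazulen-4-yl 4-hydroxybenzoate | CC1=CC[C@@]2(C)CC[C@](O)(C(C)C)[C@@H]2[C@H](OC(=O)c2ccc(O)cc2)C1 | target

**Step count and risk**
Total step count: 13. Longest linear sequence: 13 steps (1 to 20); 18 is a purchased fragment that enters at step 12.

The three steps most likely to fail:

Step 10, the proposed new reaction. The boryl group may not transfer to the fully substituted, isopropyl-bearing β-carbon. The catalytic alkoxide may move the C6=C7 alkene into conjugation with the ketone. The tertiary aldol 16 may undergo retro-aldol during oxidation. The fallback uses known reactions only, sets out from enal 11 and comes back at 16, replacing steps 7 to 10. Brown methallylboration of 11 with (−)-Ipc2B(2-methylallyl), made from (−)-Ipc2BOMe and CH2=C(CH3)CH2MgCl (Et2O, −78 °C; then NaOH/H2O2), adds to the Si face under reagent control. It gives (1S)-1-[(5R)-5-allyl-2-isopropyl-5-methylcyclopent-1-en-1-yl]-3-methylbut-3-en-1-ol F1. Ring-closing metathesis under the step 8 conditions gives (4S,8aR)-3-isopropyl-6,8a-dimethyl-1,2,4,5,8,8a-hexahydroazulen-4-ol F2. Hydroxyl-directed epoxidation with VO(acac)2 (5 mol%) and t-BuOOH in CH2Cl2 at 0 °C delivers oxygen syn to the C4 hydroxyl and anti to the 8a-methyl group and leaves the C6=C7 alkene alone. It gives (3S,3aR,4S,8aR)-3,3a-epoxy-3-isopropyl-6,8a-dimethyl-1,2,3,3a,4,5,8,8a-octahydroazulen-4-ol F3. Dess–Martin oxidation gives (3S,3aS,8aR)-3,3a-epoxy-3-isopropyl-6,8a-dimethyl-1,2,3,3a,8,8a-hexahydroazulen-4(5H)-one F4. Reduction with SmI2 (2.2 equiv, divalent samarium) and MeOH in THF at −90 °C cleaves the α C–O bond of the epoxy ketone. The samarium enolate is protonated on the face of the new C3 alkoxide, away from the 8a-methyl and isopropyl groups, and gives 16.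

Step 6, formylation of a very congested alkenyl triflate. The alkenyl-palladium intermediate may be reduced by the tin hydride before CO inserts, giving the des-formyl alkene. The fallback removes the hydride from the carbonylation, sets out from triflate 10 and comes back at 11. Alkoxycarbonylation with Pd(OAc)2 (5 mol%), Fe(C5H4PPh2)2 (dppf), CO (1 atm), MeOH and Et3N in DMF at 60 °C gives methyl (R)-5-allyl-2-isopropyl-5-methylcyclopent-1-ene-1-carboxylate F5. Reduction with i-Bu2AlH in CH2Cl2 at −78 °C gives [(5R)-5-allyl-2-isopropyl-5-methylcyclopent-1-en-1-yl]methanol F6. Oxidation of this allylic alcohol with MnO2 in CH2Cl2 gives 11.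

Step 11, facial selectivity at C4. A tertiary alkoxide exchanges slowly onto boron, so the directed pathway may be slow and hydride may enter from the methyl-bearing face instead.

Further compounds
F1 | step 10 | (1S)-1-[(5R)-5-allyl-2-isopropyl-5-methylcyclopent-1-en-1-yl]-3-methylbut-3-en-1-ol | C=CC[C@@]1(C)CCC(C(C)C)=C1[C@@H](O)CC(C)=C
F2 | step 10 | (4S,8aR)-3-isopropyl-6,8a-dimethyl-1,2,4,5,8,8a-hexahydroazulen-4-ol | CC1=CC[C@@]2(C)CCC(C(C)C)=C2[C@@H](O)C1
F3 | step 10 | (3S,3aR,4S,8aR)-3,3a-epoxy-3-isopropyl-6,8a-dimethyl-1,2,3,3a,4,5,8,8a-octahydroazulen-4-ol | CC1=CC[C@@]2(C)CC[C@@]3(C(C)C)O[C@@]23[C@@H](O)C1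
F4 | step 10 | (3S,3aS,8aR)-3,3a-epoxy-3-isopropyl-6,8a-dimethyl-1,2,3,3a,8,8a-hexahydroazulen-4(5H)-one | CC1=CC[C@@]2(C)CC[C@@]3(C(C)C)O[C@@]23C(=O)C1
F5 | step 6 | methyl (R)-5-allyl-2-isopropyl-5-methylcyclopent-1-ene-1-carboxylate | C=CC[C@@]1(C)CCC(C(C)C)=C1C(=O)OC
F6 | step 6 | [(5R)-5-allyl-2-isopropyl-5-methylcyclopent-1-en-1-yl]methanol | C=CC[C@@]1(C)CCC(C(C)C)=C1CO
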